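**Retrosynthetic overview**
1. The C5 phenol is freed last from a benzyl ether. The C2–CH3 bond is cut back to an anomeric acetate, with methyl added trans to the C4 aryl group through the oxocarbenium ion.
2. The acetate comes from (S)-4-aryl-dihydrocoumarin 9 by half-reduction of the lactone.
3. Key disconnection, C4–naphthyl: (R)-4-boryl-dihydrocoumarin 6 (a chiral boron homoenolate equivalent, C4 as the nucleophile) plus 4-iodo-1,8-dimethoxynaphthalene 8 (the arene as the electrophile), joined by a stereoretentive Pd coupling.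
4. Boronate 6 comes from Cu-catalysed asymmetric conjugate borylation of 5-(benzyloxy)coumarin 5, which is made from 2,6-dihydroxybenzaldehyde; iodide 8 comes from 1,8-dimethoxynaphthalene.
5. Ring order: the benzene and naphthalene rings are bought. The only ring formed is the pyranone (step 1), carried through as lactone, then acetal, then chroman.

Assumption: which hand of the Josiphos ligand gives (R)-6 is not predicted here and must be fixed in a first run (both hands are sold); step 3 is written with the hand that gives (R)-6. The target is the 2,4-trans isomer, (2R,4S).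

**Step 1**
Reactants: 1 2,6-dihydroxybenzaldehyde; 2 ethyl (triphenylphosphoranylidene)acetate
Product: 4 5-hydroxy-2H-chromen-2-one, via ethyl 2,6-dihydroxycinnamate 3 (not isolated)
Conditions: N,N-diethylaniline, reflux (ca. 215 °C), 4 h
Reagents that add atoms: none
Why: Wittig olefination with the stabilised ylide gives the cinnamate, which at this temperature isomerises E to Z and lactonises onto one of the two equivalent ortho hydroxyls (Wittig–lactonisation coumarin synthesis); no stereocentre is formed.

**Step 2**
Reactants: 4 5-hydroxy-2H-chromen-2-one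
Product: 5 5-(benzyloxy)-2H-chromen-2-one
Conditions: BnBr, K2CO3, acetone, reflux
Reagents that add atoms: benzyl bromide, BrCc1ccccc1
Why: Williamson etherification of the only phenol; benzyl survives Cu/alkoxide, Pd/Ag2O, DIBAL-H and AlMe3 and is later removed without touching the naphthyl methyl ethers.

**Step 3**
Reactants: 5 5-(benzyloxy)-2H-chromen-2-one
Product: 6 (4R)-5-(benzyloxy)-4-(4,4,5,5-tetramethyl-1,3,2-dioxaborolan-2-yl)chroman-2-one
Conditions: B2pin2 (1.2 equiv), CuCl (5 mol %), NaOt-Bu (10 mol %), Josiphos SL-J001 (6 mol %, hand that gives 4R), i-PrOH (2 equiv), THF, 0 °C to rt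
Reagents that add atoms: bis(pinacolato)diboron, CC1(C)OB(OC1(C)C)B1OC(C)(C)C(C)(C)O1
Why: Copper(I)-boryl conjugate addition (Yun-type asymmetric β-borylation of an unsaturated lactone) places boron on C4, the chiral bisphosphine–Cu–Bpin adding to one face of the C3=C4 bond to set C4 as R; i-PrOH replaces MeOH as the proton source to spare the aryl-ester lactone.

**Step 4**
Reactants: 7 1,8-dimethoxynaphthalene
Product: 8 4-iodo-1,8-dimethoxynaphthalene
Conditions: NIS (1.0 equiv), TFA (cat.), MeCN, 0 °C to rt
Reagents that add atoms: N-iodosuccinimide, O=C1CCC(=O)N1I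
Why: Electrophilic aromatic iodination of the activated, symmetric naphthalene goes para to a methoxy group, so one equivalent gives the 4-iodide.

**Step 5**
Reactants: 6 (4R)-5-(benzyloxy)-4-(4,4,5,5-tetramethyl-1,3,2-dioxaborolan-2-yl)chroman-2-one; 8 4-iodo-1,8-dimethoxynaphthalene
Product: 9 (4S)-5-(benzyloxy)-4-(4,5-dimethoxynaphthalen-1-yl)chroman-2-one
Conditions: Pd2(dba)3 (4 mol %), PPh3 (Pd:P 1:8), Ag2O (1.5 equiv), DME, 85 °C
Reagents that add atoms: none
Why: Proposed new method: the β-boryl lactone acts as a chiral homoenolate equivalent, with Ag2O-assisted transmetalation of the secondary benzylic C–B bond to the arylpalladium iodide through a closed four-centre transition state (retention, because the in-ring lactone carbonyl cannot reach boron to open an invertive pathway) giving a β-palladated lactone that reductively eliminates with the naphthyl group before β-hydride elimination under high PPh3 loading, so (R)-6 gives (S)-9; the closest known reaction types are the stereoretentive Suzuki–Miyaura coupling of secondary benzylic pinacol boronates (Pd/PPh3/Ag2O) and the cross-coupling of β-trifluoroborato carbonyl compounds.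

**Step 6**
Reactants: 9 (4S)-5-(benzyloxy)-4-(4,5-dimethoxynaphthalen-1-yl)chroman-2-one
Product: 11 (4S)-5-(benzyloxy)-4-(4,5-dimethoxynaphthalen-1-yl)chroman-2-yl acetate (C2 anomers), via lactol 10 (not isolated)
Conditions: DIBAL-H (1.1 equiv), CH2Cl2, −78 °C; Rochelle salt work-up; crude lactol, Ac2O, pyridine, DMAP (cat.), CH2Cl2, 0 °C
Reagents that add atoms: acetic anhydride, CC(=O)OC(C)=O
Why: DIBAL-H half-reduction of the lactone stops at the cyclic hemiacetal at −78 °C and O-acetylation gives the α-acetoxy ether; C4 is untouched and the C2 anomer ratio is irrelevant.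

**Step 7**
Reactants: 11 (4S)-5-(benzyloxy)-4-(4,5-dimethoxynaphthalen-1-yl)chroman-2-yl acetate
Product: 13 (2R,4S)-5-(benzyloxy)-4-(4,5-dimethoxynaphthalen-1-yl)-2-methylchroman, via oxocarbenium ion 12 (not isolated)
Conditions: AlMe3 (3 equiv), CH2Cl2, −78 to 0 °C
Reagents that add atoms: trimethylaluminium, C[Al](C)C
Why: AlMe3 ionises the anomeric acetate and transfers methyl to C2 (Lewis acid-mediated substitution of an α-acetoxy ether via the aryl-oxocarbenium ion) from the face opposite the C4 naphthyl group, which is held pseudoaxial by strain against the C5 benzyloxy group and blocks its own face, giving the 2,4-trans (2R) product.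

**Step 8**
Reactants: 13 (2R,4S)-5-(benzyloxy)-4-(4,5-dimethoxynaphthalen-1-yl)-2-methylchroman
Product: 14 Cladonaphchrom A, (2R,4S)-4-(4,5-dimethoxynaphthalen-1-yl)-2-methylchroman-5-ol
Conditions: H2 (1 atm), 10% Pd/C, EtOAc/MeOH, rt
Reagents that add atoms: none
Why: Hydrogenolysis of the aryl benzyl ether frees the phenol; the methyl ethers, the chroman C–O bonds and both stereocentres are inert under these conditions.

**Compound list**
1 | 2,6-dihydroxybenzaldehyde | O=Cc1c(O)cccc1O | starting material
2 | ethyl (triphenylphosphoranylidene)acetate | CCOC(=O)C=P(c1ccccc1)(c1ccccc1)c1ccccc1 | starting material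
3 | ethyl 3-(2,6-dihydroxyphenyl)prop-2-enoate (ethyl 2,6-dihydroxycinnamate, E/Z) | CCOC(=O)C=Cc1c(O)cccc1O | intermediate
4 | 5-hydroxy-2H-chromen-2-one | O=C1C=Cc2c(O)cccc2O1 | intermediate
5 | 5-(benzyloxy)-2H-chromen-2-one | O=C1C=Cc2c(OCc3ccccc3)cccc2O1 | intermediate
6 | (4R)-5-(benzyloxy)-4-(4,4,5,5-tetramethyl-1,3,2-dioxaborolan-2-yl)chroman-2-one | CC1(C)OB(OC1(C)C)[C@@H]2CC(=O)Oc3cccc(OCc4ccccc4)c32 | intermediate
7 | 1,8-dimethoxynaphthalene | COc1cccc2cccc(OC)c12 | starting material
8 | 4-iodo-1,8-dimethoxynaphthalene | COc1cccc2c(I)ccc(OC)c12 | intermediate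
9 | (4S)-5-(benzyloxy)-4-(4,5-dimethoxynaphthalen-1-yl)chroman-2-one | COc1cccc2c([C@@H]3CC(=O)Oc4cccc(OCc5ccccc5)c43)ccc(OC)c12 | intermediate
10 | (4S)-5-(benzyloxy)-4-(4,5-dimethoxynaphthalen-1-yl)chroman-2-ol (lactol, C2 anomers) | COc1cccc2c([C@@H]3CC(O)Oc4cccc(OCc5ccccc5)c43)ccc(OC)c12 | intermediate
11 | (4S)-5-(benzyloxy)-4-(4,5-dimethoxynaphthalen-1-yl)chroman-2-yl acetate (C2 anomers) | COc1cccc2c([C@@H]3CC(OC(C)=O)Oc4cccc(OCc5ccccc5)c43)ccc(OC)c12 | intermediate
12 | (4S)-5-(benzyloxy)-4-(4,5-dimethoxynaphthalen-1-yl)-3,4-dihydrochromenylium (oxocarbenium ion) | COc1cccc2c([C@@H]3CC=[O+]c4cccc(OCc5ccccc5)c43)ccc(OC)c12 | intermediate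
13 | (2R,4S)-5-(benzyloxy)-4-(4,5-dimethoxynaphthalen-1-yl)-2-methylchroman | COc1cccc2c([C@@H]3C[C@@H](C)Oc4cccc(OCc5ccccc5)c43)ccc(OC)c12 | intermediate
14 | Cladonaphchrom A, (2R,4S)-4-(4,5-dimethoxynaphthalen-1-yl)-2-methylchroman-5-ol | COc1cccc2c([C@@H]3C[C@@H](C)Oc4cccc(O)c43)ccc(OC)c12 | target

**Step count**
Total: 8 steps. Longest linear sequence: 7 steps (1, 2, 3, 5, 6, 7, 8); step 4 is the side branch.

**Steps most likely to fail, with fallbacks**

Step 5 (key coupling). The hindered cyclic benzylic boronate may transmetalate slowly, the alkylpalladium may lose β-hydride to give back coumarin 5, or the enantiomeric purity may erode. The fallback sets out from 6 and replaces two-electron transmetalation by single-electron transmetalation. KHF2 in aqueous MeOH converts 6 into potassium [(4R)-5-(benzyloxy)-2-oxochroman-4-yl]trifluoroborate F1. F1 is then coupled with iodide 8 under Ir photoredox/nickel dual catalysis (Ir[dF(CF3)ppy]2(bpy)PF6, NiCl2·glyme, a chiral bi(oxazoline) ligand, 2,6-lutidine, dioxane, blue LEDs, rt). The benzylic β-lactone radical is captured by the chiral aryl-nickel species, so C4 is then set by the nickel ligand and not by the boron stereocentre, and racemic boronate would also serve. The fallback comes back to the route at 9.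

Step 3 (asymmetric borylation). The β-carbon sits next to the C5 benzyloxy group, the lactone may be opened by the alcohol, and the selectivity on this substrate is unproven. The fallback sets out from 5 and gives up catalytic induction for resolution. A more active achiral catalyst (CuCl/Xantphos, NaOt-Bu, B2pin2, i-PrOH, THF) gives racemic 5-(benzyloxy)-4-(4,4,5,5-tetramethyl-1,3,2-dioxaborolan-2-yl)chroman-2-one F2. Preparative chiral SFC takes out the (R)-half, which is 6; the (S)-half is set aside. The fallback comes back to the route at 6.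

Step 7 (C2 methylation). The trans selectivity rests on a conformational argument, and the oxocarbenium ion could instead lose a proton to the 4H-chromene. The fallback sets out from 9 and sets C2 by reagent control plus a stereospecific ring closure. MeLi (1.0 equiv, THF, −78 °C) opens the lactone to (4S)-4-[2-(benzyloxy)-6-hydroxyphenyl]-4-(4,5-dimethoxynaphthalen-1-yl)butan-2-one F3. (R)-Me-CBS with BH3·SMe2 reduces the ketone to (2S,4S)-4-[2-(benzyloxy)-6-hydroxyphenyl]-4-(4,5-dimethoxynaphthalen-1-yl)butan-2-ol F4. Intramolecular Mitsunobu etherification (PPh3, DIAD, THF, 0 °C) closes the ring with inversion at C2 and gives the (2R,4S) chroman. The fallback comes back to the route at 13.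

**Further compounds**
F1 | step 5 | potassium [(4R)-5-(benzyloxy)-2-oxochroman-4-yl]trifluoroborate | [K+].F[B-](F)(F)[C@@H]1CC(=O)Oc2cccc(OCc3ccccc3)c21
F2 | step 3 | racemic 5-(benzyloxy)-4-(4,4,5,5-tetramethyl-1,3,2-dioxaborolan-2-yl)chroman-2-one | CC1(C)OB(OC1(C)C)C2CC(=O)Oc3cccc(OCc4ccccc4)c32
F3 | step 7 | (4S)-4-[2-(benzyloxy)-6-hydroxyphenyl]-4-(4,5-dimethoxynaphthalen-1-yl)butan-2-one | COc1cccc2c([C@H](CC(C)=O)c3c(O)cccc3OCc3ccccc3)ccc(OC)c12
F4 | step 7 | (2S,4S)-4-[2-(benzyloxy)-6-hydroxyphenyl]-4-(4,5-dimethoxynaphthalen-1-yl)butan-2-ol | COc1cccc2c([C@H](C[C@H](C)O)c3c(O)cccc3OCc3ccccc3)ccc(OC)c12
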